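## Retrosynthetic overview

- **Numbering (daucane).** C1 is the quaternary ring-fusion carbon carrying the angular CH3. C2 and C3 are the cyclopentane CH2 groups, C4 the carbinol carbon (iPr), C5 the ring-fusion CH. C6 is CHOBz, C7 CH2, C8/C9 the oxirane carbons (C8 carries CH3), C10 CH2.
- **Enabling feature.** In the cyclopentane, the methyl-bearing quaternary C1 and the tertiary carbinol C4 both flank C5 and are bridged by two unsubstituted CH2 groups (C2, C3). So C1–CH3 maps onto a tertiary radical made by H-atom transfer to an exocyclic C1=CH2, C4–OH maps onto a ketone, and C2–C3 maps onto an acceptor olefin (acrolein, formyl group removed afterwards).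
- **Endgame disconnections.** Benzoate by acylation of 6α-OH; oxirane by 6α-OH-directed epoxidation of C8=C9; 6α-OH by 4β-OH-directed reduction of the 6-ketone; formyl group by decarbonylation.
- **Key-step precursor.** Monocyclic cycloheptene 17, from an Evans syn aldol (sets C5, with C6 as a relay centre) and ring-closing metathesis (C8=C9).
- **Ring order.** Cycloheptene (step 8), then cyclopentane (step 9, last ring of the carbon skeleton). The oxirane is a late functional-group oxidation on the finished skeleton.

Key step: step 9

Remark: C3 of 21 (the formyl-bearing carbon) is expected as an epimer mixture and is erased in step 10, so it is drawn without configuration.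

## Route

Step 1
Reactants: 1 3-chloro-2-(chloromethyl)prop-1-ene (excess); 2 vinylmagnesium bromide
Product: 3 2-(chloromethyl)penta-1,4-diene
Conditions: Li2CuCl4 (cat.), THF, −30 to 0 °C
Reagents that add atoms: none
Why: Copper-catalysed allylic substitution, in which SN2 and SN2' give the same product because 1 is symmetric, and an excess of 1 should limit double substitution.

Step 2
Reactants: 3 2-(chloromethyl)penta-1,4-diene
Product: 5 3-methylidenehex-5-enoic acid, via allylic Grignard reagent 4 (not isolated)
Conditions: Mg turnings (excess), THF, 0 °C, slow addition; CO2, −20 °C; 1 M HCl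
Reagents that add atoms: carbon dioxide O=C=O
Why: Carboxylation of an allylic Grignard reagent whose two allyl termini are equivalent CH2 groups, so attack through either end should give the same β,γ-unsaturated acid.

Step 3
Reactants: 5 3-methylidenehex-5-enoic acid; 6 (S)-4-benzyl-1,3-oxazolidin-2-one
Product: 8 (S)-4-benzyl-3-(3-methylidenehex-5-enoyl)-1,3-oxazolidin-2-one, via mixed pivalic anhydride 7 (not isolated)
Conditions: PivCl, Et3N, THF, −20 °C; then LiCl, 6, rt
Reagents that add atoms: none
Why: N-Acylation of the oxazolidinone through the mixed anhydride needs no strong base, so the 1,1-disubstituted olefin should stay out of conjugation.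

Step 4
Reactants: 9 3-methylbut-3-en-1-ol
Product: 10 3-methylbut-3-enal
Conditions: PhI(OAc)2, TEMPO (cat.), CH2Cl2, 0 °C to rt; used at once as a solution
Reagents that add atoms: none
Why: TEMPO/PhI(OAc)2 oxidation of a primary alcohol stops at the aldehyde and is close to neutral, so the β,γ-double bond should not move.

Step 5
Reactants: 8 (S)-4-benzyl-3-(3-methylidenehex-5-enoyl)-1,3-oxazolidin-2-one; 10 3-methylbut-3-enal
Product: 13 (S)-4-benzyl-3-[(2S,3R)-3-hydroxy-5-methyl-2-(penta-1,4-dien-2-yl)hex-5-enoyl]-1,3-oxazolidin-2-one, via boron enolate 11 (not isolated), via boron aldolate 12 (not isolated)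
Conditions: Bu2BOTf, Et3N, CH2Cl2, −78 to 0 °C; 10, −78 to 0 °C; pH 7 buffer, MeOH, H2O2
Reagents that add atoms: none
Why: Evans syn aldol addition, in which the (Z)-boron enolate 11 reacts at its α-carbon through a Zimmerman–Traxler chair on the face away from the benzyl group, setting C5 (final configuration) and C6 (6β, a relay centre) as the (2S,3R) syn pair.

Step 6
Reactants: 13 the syn aldol imide
Product: 14 (2S,3R)-3-hydroxy-N-methoxy-N,5-dimethyl-2-(penta-1,4-dien-2-yl)hex-5-enamide
Conditions: MeNH(OMe)·HCl, AlMe3, CH2Cl2, −10 °C to rt; aq. HCl work-up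
Reagents that add atoms: N,O-dimethylhydroxylamine hydrochloride CNOC.Cl
Why: Weinreb transamidation with the aluminium amide, helped by the free β-hydroxyl group, cleaves the exocyclic imide carbonyl without touching C5 and returns the auxiliary.

Step 7
Reactants: 14 the Weinreb amide; 15 isopropylmagnesium chloride
Product: 16 (4S,5R)-5-hydroxy-2,7-dimethyl-4-(penta-1,4-dien-2-yl)oct-7-en-3-one
Conditions: 15 (3.5 equiv), THF, −20 to 0 °C; aq. NH4Cl
Reagents that add atoms: none
Why: Weinreb ketone synthesis, in which an N-methoxy-N-methylamide takes up a single equivalent of Grignard reagent, and the low temperature should keep the acidic allylic C5–H in place.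

Step 8
Reactants: 16 the acyclic hydroxy ketone
Product: 17 1-[(1S,2R)-2-hydroxy-4-methyl-7-methylidenecyclohept-4-en-1-yl]-2-methylpropan-1-one
Conditions: second-generation Grubbs catalyst (5 mol %), 1,4-benzoquinone (cat.), CH2Cl2 (2 mM), reflux
Reagents that add atoms: none
Why: Ring-closing metathesis, in which the catalyst loads on the only monosubstituted olefin and closes onto the methallyl olefin to give the seven-membered ring with the trisubstituted C8=C9 bond, while the hindered C1=CH2 group could only give a three-membered ring or a tetrasubstituted cyclopentene and should stay untouched.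

Step 9
Reactants: 17 the cycloheptene hydroxy ketone; 18 acrolein
Product: 21 4β,6β-dihydroxy-5αH-dauc-8-ene-3-carbaldehyde (1β-methyl; C3 epimers), via tertiary radical 19 (not isolated), via iron enolate 20 (not isolated)
Conditions: Fe(acac)3 (20 mol %), PhSiH2(OiPr) (2 equiv), 18 (3 equiv), ClCH2CH2Cl/(CH2OH)2 5:1, 0 °C to rt
Reagents that add atoms: none
Why: Proposed new method: Fe(acac)3 and the silane generate an iron hydride that transfers H• to the terminal CH2 of C1=CH2 (this creates the angular methyl group and the tertiary C1 radical 19), 19 adds to acrolein, the α-formyl radical is reduced by divalent iron to the trivalent-iron enolate 20, and C3 of 20 attacks the C4 ketone. The closest known reaction type is the MHAT-initiated radical–polar crossover (4+2) annulation of γ,δ-unsaturated carbonyl compounds with enals and enones (Giese addition, then aldol addition); here the donor is a β,γ-unsaturated ketone, so a five-membered ring results, which has not been shown. The cyclopentane C1–C2–C3–C4–C5 is closed at C3–C4 in a 5-(enolexo)-exo-trig aldol addition, a bond that is not part of the ring fusion. At C1, strain between the new methyl group and the isobutyryl group on C5 holds the acyl group pseudo-axial on the β face, so acrolein is taken up intermolecularly from the α face, anti to it, which fixes the trans ring fusion before the ring exists. At C4, the ketone reacts in the rotamer with C=O eclipsing C5–C6 (hydrogen bond or iron chelate to the C6 hydroxyl, isopropyl turned outward) and can be reached by C3 only from the side of C1, which gives 4β-OH and 4α-isopropyl, while C3 forms as a mixture and is erased in step 10. The step needs H• transfer to C1=CH2 rather than to the trisubstituted C8=C9 bond (secured by the unhindered terminal CH2), Giese addition faster than reduction of 19 (excess acrolein), and aldol addition faster than protonation of 20 (intramolecular five-ring closure, little proton donor).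

Step 10
Reactants: 21 the hydroxy aldehyde
Product: 22 dauc-8-ene-4β,6β-diol (5αH; 6-epi-jaeschkeanadiol)
Conditions: [RhCl(cod)]2 (5 mol %), dppp (10 mol %), p-xylene, 140 °C, argon purge
Reagents that add atoms: none
Why: Tsuji–Wilkinson decarbonylation (oxidative addition of the formyl C–H bond, CO extrusion, C–H reductive elimination) replaces CHO by H at C3 and so erases the only undefined centre.

Step 11
Reactants: 22 6-epi-jaeschkeanadiol
Product: 23 4β-hydroxy-5αH-dauc-8-en-6-one
Conditions: Dess–Martin periodinane, CH2Cl2, 0 °C to rt
Reagents that add atoms: none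
Why: Dess–Martin oxidation converts the only secondary alcohol into the ketone under non-basic conditions, so the tertiary aldol unit, C5 and the β,γ-olefin should be kept.

Step 12
Reactants: 23 the β-hydroxy ketone
Product: 25 dauc-8-ene-4β,6α-diol (5αH; jaeschkeanadiol), via alkoxyborohydride 24 (not isolated)
Conditions: Me4NBH(OAc)3, MeCN/AcOH 1:1, −30 °C
Reagents that add atoms: none
Why: Evans–Saksena reduction, in which the 4β-hydroxyl group exchanges onto boron (24) and delivers hydride intramolecularly to the β face of C6=O through a chair-like six-membered transition state, giving the anti-1,3-diol, that is the 6α-alcohol.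

Step 13
Reactants: 25 jaeschkeanadiol
Product: 26 8α,9α-epoxy-5αH-daucane-4β,6α-diol
Conditions: VO(acac)2 (5 mol %), t-BuOOH (decane), CH2Cl2, 0 °C to rt
Reagents that add atoms: tert-butyl hydroperoxide CC(C)(C)OO
Why: Hydroxyl-directed epoxidation, in which the homoallylic 6α-hydroxyl group binds the vanadium alkyl peroxide and delivers oxygen to the α face of C8=C9, setting C8 and C9.

Step 14
Reactants: 26 the epoxy diol; 27 benzoic anhydride
Product: 28 8α,9α-epoxy-4β-hydroxy-5αH-daucan-6α-yl benzoate (target)
Conditions: 27, DMAP (cat.), pyridine, 40 °C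
Reagents that add atoms: none
Why: DMAP-catalysed acylation is selective for the secondary 6α-hydroxyl group because the 4β-hydroxyl group is tertiary and flanked by isopropyl, and the non-acidic medium should keep the oxirane closed.

## Compound list

1 | 3-chloro-2-(chloromethyl)prop-1-ene | C=C(CCl)CCl | starting material
2 | vinylmagnesium bromide | C=C[Mg]Br | starting material
3 | 2-(chloromethyl)penta-1,4-diene | C=CCC(=C)CCl | intermediate
4 | (2-methylidenepent-4-en-1-yl)magnesium chloride | C=CCC(=C)C[Mg]Cl | intermediate
5 | 3-methylidenehex-5-enoic acid | C=CCC(=C)CC(=O)O | intermediate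
6 | (S)-4-benzyl-1,3-oxazolidin-2-one | O=C1OC[C@H](Cc2ccccc2)N1 | starting material
7 | 3-methylidenehex-5-enoic pivalic anhydride | C=CCC(=C)CC(=O)OC(=O)C(C)(C)C | intermediate
8 | (S)-4-benzyl-3-(3-methylidenehex-5-enoyl)-1,3-oxazolidin-2-one | O=C1OC[C@H](Cc2ccccc2)N1C(=O)CC(=C)CC=C | intermediate
9 | 3-methylbut-3-en-1-ol | CC(=C)CCO | starting material
10 | 3-methylbut-3-enal | CC(=C)CC=O | intermediate
11 | (Z)-dibutylboron enolate of 8 | CCCCB(CCCC)O/C(=C\C(=C)CC=C)N1C(=O)OC[C@@H]1Cc1ccccc1 | intermediate
12 | dibutylboron aldolate of 13 | O=C1OC[C@H](Cc2ccccc2)N1C(=O)[C@@H](C(=C)CC=C)[C@H](OB(CCCC)CCCC)CC(C)=C | intermediate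
13 | (S)-4-benzyl-3-[(2S,3R)-3-hydroxy-5-methyl-2-(penta-1,4-dien-2-yl)hex-5-enoyl]-1,3-oxazolidin-2-one | O=C1OC[C@H](Cc2ccccc2)N1C(=O)[C@@H](C(=C)CC=C)[C@H](O)CC(C)=C | intermediate
14 | (2S,3R)-3-hydroxy-N-methoxy-N,5-dimethyl-2-(penta-1,4-dien-2-yl)hex-5-enamide | CON(C)C(=O)[C@@H](C(=C)CC=C)[C@H](O)CC(C)=C | intermediate
15 | isopropylmagnesium chloride | CC(C)[Mg]Cl | starting material
16 | (4S,5R)-5-hydroxy-2,7-dimethyl-4-(penta-1,4-dien-2-yl)oct-7-en-3-one | CC(C)C(=O)[C@@H](C(=C)CC=C)[C@H](O)CC(C)=C | intermediate
17 | 1-[(1S,2R)-2-hydroxy-4-methyl-7-methylidenecyclohept-4-en-1-yl]-2-methylpropan-1-one | CC(C)C(=O)[C@H]1C(=C)CC=C(C)C[C@H]1O | intermediate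
18 | acrolein | C=CC=O | starting material
19 | tertiary C1 radical from 17 (H• added to the exocyclic CH2) | CC(C)C(=O)[C@H]1[C](C)CC=C(C)C[C@H]1O | intermediate
20 | trivalent-iron enolate of the Giese adduct (drawn as the enolate anion) | CC(C)C(=O)[C@H]1[C@](C)(CC=C[O-])CC=C(C)C[C@H]1O | intermediate
21 | 4β,6β-dihydroxy-5αH-dauc-8-ene-3-carbaldehyde (1β-methyl, trans-fused, C3 epimers) | CC(C)[C@]1(O)C(C=O)C[C@]2(C)CC=C(C)C[C@@H](O)[C@H]21 | intermediate
22 | dauc-8-ene-4β,6β-diol (5αH, 6-epi-jaeschkeanadiol) | CC(C)[C@]1(O)CC[C@]2(C)CC=C(C)C[C@@H](O)[C@H]21 | intermediate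
23 | 4β-hydroxy-5αH-dauc-8-en-6-one | CC(C)[C@]1(O)CC[C@]2(C)CC=C(C)CC(=O)[C@H]21 | intermediate
24 | 4-O-bound diacetoxyborohydride of 23 | CC(C)[C@]1(O[BH-](OC(C)=O)OC(C)=O)CC[C@]2(C)CC=C(C)CC(=O)[C@H]21 | intermediate
25 | dauc-8-ene-4β,6α-diol (5αH, jaeschkeanadiol) | CC(C)[C@]1(O)CC[C@]2(C)CC=C(C)C[C@H](O)[C@H]21 | intermediate
26 | 8α,9α-epoxy-5αH-daucane-4β,6α-diol | CC(C)[C@]1(O)CC[C@]2(C)C[C@@H]3O[C@]3(C)C[C@H](O)[C@H]21 | intermediate
27 | benzoic anhydride | O=C(OC(=O)c1ccccc1)c1ccccc1 | starting material
28 | 8α,9α-epoxy-4β-hydroxy-5αH-daucan-6α-yl benzoate | CC(C)[C@]1(O)CC[C@]2(C)C[C@@H]3O[C@]3(C)C[C@H](OC(=O)c3ccccc3)[C@H]21 | target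

## Step count

Total step count: 14.
Longest linear sequence: 13 steps (steps 1–3 and 5–14; step 4 is a one-step side branch).

## Steps most likely to fail

**1. Step 9.**
What may go wrong:
- hydrogen-atom transfer to the ring olefin;
- reduction of the tertiary radical before it meets acrolein;
- protonation of the enolate before ring closure;
- insufficient facial selectivity in the Giese addition.

Fallback (known chemistry, from 17 back to 21): the two C–C bonds are made in separate operations. A reductive olefin coupling (MHAT Giese addition) of 17 with acrolein is run under protic conditions (Fe(acac)3, PhSiH3, EtOH, 60 °C), where the enolate is protonated on purpose. This should give the open keto aldehyde 3-[(1R,6R,7S)-6-hydroxy-1,4-dimethyl-7-(2-methylpropanoyl)cyclohept-3-en-1-yl]propanal F1. An amine-catalysed 5-enolexo aldol addition (pyrrolidine/AcOH or L-proline, DMSO, rt), with the aldehyde as enamine donor and the isopropyl ketone as acceptor, should then close C3–C4 and return to 21.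

**2. Step 10.**
What may go wrong:
- retro-aldol cleavage or dehydration of the β-hydroxy aldehyde at the temperature needed;
- β-hydride elimination from the alkylrhodium species;
- migration of the ring olefin.

Fallback (from 21 back to 22): the carbon is removed as CO2 at room temperature instead of as CO. Pinnick oxidation (NaClO2, NaH2PO4, 2-methylbut-2-ene, t-BuOH/H2O) should give 4β,6β-dihydroxy-5αH-dauc-8-ene-3-carboxylic acid F2. Photoredox hydrodecarboxylation (9-mesityl-10-methylacridinium tetrafluoroborate, PhSSPh, iPr2NEt, CF3CH2OH, blue light) should then give 22.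

**3. Step 12.**
What may go wrong:
- slow ligand exchange of the hindered tertiary alcohol at boron, so that undirected hydride attack from the less hindered α face competes and returns the 6β-alcohol;
- acid-induced migration of the β,γ-olefin.

Fallback (from 23 directly to 25): single-electron reduction replaces hydride delivery. SmI2 in THF/MeOH at 0 °C reduces β-hydroxy ketones through a samarium-chelated ketyl to the anti-1,3-diol, which here is also the more stable equatorial 6α-alcohol. This fallback makes no new compound (F0).

## Further compounds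

F1 | step 9 | 3-[(1R,6R,7S)-6-hydroxy-1,4-dimethyl-7-(2-methylpropanoyl)cyclohept-3-en-1-yl]propanal | CC(C)C(=O)[C@H]1[C@](C)(CCC=O)CC=C(C)C[C@H]1O
F2 | step 10 | 4β,6β-dihydroxy-5αH-dauc-8-ene-3-carboxylic acid (C3 epimers) | CC(C)[C@]1(O)C(C(=O)O)C[C@]2(C)CC=C(C)C[C@@H](O)[C@H]21
F0 | step 12 | none | none
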